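**Plan**

- Retrosynthesis: after removal of the 4'-O-acetyl and 7-O-silyl groups, ring C is cut at C4–C4a (Friedel–Crafts acylation by a 3-aryl-3-aryloxypropanoic acid).
- Ring A is then cut at C5–C6, C7–C8 and C4a–C5 into a 3-alkoxy-2-prenylcyclobutenone and a prenyl siloxyalkyne; the cyclobutenone is cut at its O1–C2 enol ether bond.
- Enabling feature: ring A is a fully substituted phloroglucinol in which O1, O5 and O7 alternate with C4a, C6 and C8. An alkoxy vinylketene (C5, C8, C8a, C4a) and an ynol ether (C6, C7) deliver exactly this pattern, with the three oxygens already differentiated as alkyl ether, free phenol and silyl ether.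
- Forward: ring B is bought (4-acetoxybenzoic acid); one siloxyalkyne serves twice (cyclobutane-1,3-dione via dichloroketene, then benzannulation partner); ring A arises in step 9, ring C in step 11, followed by two deprotections.
- Stereochemistry: C2 is set as the (R)-carbinol by Noyori transfer hydrogenation of a β-keto ester, inverted to (S) in a Mitsunobu etherification and carried unchanged to the end.

Key step: step 9

Remark: 2-prenylcyclobutane-1,3-dione is formulated as its enol 13; its two oxygens are equivalent, so O-alkylation can give only one enol ether.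

**Route**

Step 1
Reactants: 1 4-acetoxybenzoic acid; 2 Meldrum's acid (2,2-dimethyl-1,3-dioxane-4,6-dione)
Product: 3 4-[(2,2-dimethyl-4,6-dioxo-1,3-dioxan-5-ylidene)(hydroxy)methyl]phenyl acetate
Conditions: DCC, DMAP, CH2Cl2, 0 °C to rt
Reagents that add atoms: none
Why: Carbodiimide/DMAP-mediated C-acylation of Meldrum's acid, a carbon acid acidic enough to be acylated through the acylpyridinium ion, should give the enolised acyl derivative while the aryl acetate is untouched.

Step 2
Reactants: 3 4-[(2,2-dimethyl-4,6-dioxo-1,3-dioxan-5-ylidene)(hydroxy)methyl]phenyl acetate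
Product: 4 allyl 3-(4-acetoxyphenyl)-3-oxopropanoate
Conditions: allyl alcohol (3 equiv), toluene, 90 °C
Reagents that add atoms: allyl alcohol, C=CCO
Why: Thermal alcoholysis of an acyl Meldrum's acid (β-keto ester synthesis with loss of acetone and CO2) needs neither acid nor base, so the phenolic acetate should not transesterify.

Step 3
Reactants: 4 allyl 3-(4-acetoxyphenyl)-3-oxopropanoate
Product: 5 allyl (3R)-3-(4-acetoxyphenyl)-3-hydroxypropanoate
Conditions: RuCl[(R,R)-TsDPEN](p-cymene) (1 mol %), HCO2H/Et3N (5:2), EtOAc, 30 °C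
Reagents that add atoms: none
Why: Noyori asymmetric transfer hydrogenation of an aryl ketone, in which the (R,R)-ligand should deliver hydride to the Si face (the sense that turns acetophenone into (R)-1-phenylethanol) and so set the (R)-carbinol, while the allyl alkene and the acetate are not reduced by this catalyst.

Step 4
Reactants: 6 1-bromo-3-methylbut-2-ene (prenyl bromide)
Product: 7 5-methylhex-4-en-1-yne
Conditions: HC≡CMgBr, CuCl (5 mol %), THF, 0 to 45 °C
Reagents that add atoms: ethynylmagnesium bromide, C#C[Mg]Br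
Why: Copper-catalysed coupling of an alkynyl Grignard reagent with an allylic bromide should join the acetylide to the unhindered primary carbon of the prenyl unit (SN2 rather than SN2' regiochemistry) and give the skipped enyne.

Step 5
Reactants: 7 5-methylhex-4-en-1-yne
Product: 10 triisopropyl[(5-methylhex-4-en-1-yn-1-yl)oxy]silane, via lithium acetylide 8 (not isolated), via lithium ynolate 9 (not isolated)
Conditions: LiN(SiMe3)2, THF, −78 °C; then t-BuOOLi (from t-BuOOH and LiN(SiMe3)2), THF, −78 to 0 °C; then TIPSOTf, −78 °C to rt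
Reagents that add atoms: tert-butyl hydroperoxide, CC(C)(C)OO; triisopropylsilyl trifluoromethanesulfonate, CC(C)[Si](OS(=O)(=O)C(F)(F)F)(C(C)C)C(C)C
Why: Oxidation of a lithium acetylide by oxygen transfer from lithium tert-butyl peroxide to the ynolate, followed by O-silylation with the bulky silyl triflate, is the standard siloxyalkyne synthesis, and the trisubstituted alkene is inert to the nucleophilic peroxide.

Step 6
Reactants: 10 triisopropyl[(5-methylhex-4-en-1-yn-1-yl)oxy]silane
Product: 11 4,4-dichloro-2-(3-methylbut-2-en-1-yl)-3-[(triisopropylsilyl)oxy]cyclobut-2-en-1-one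
Conditions: Cl3CCOCl (slow addition), Zn–Cu couple, Et2O/DME, 0 °C
Reagents that add atoms: trichloroacetyl chloride, ClC(=O)C(Cl)(Cl)Cl
Why: Ketene–ynol ether [2+2] cycloaddition in which the nucleophilic prenyl-bearing alkyne carbon should attack the carbonyl carbon of dichloroketene generated in the flask, giving the 3-siloxycyclobutenone regiochemistry, with the ynol ether far more reactive than the isolated trisubstituted alkene and DME binding the ZnCl2 formed.

Step 7
Reactants: 11 4,4-dichloro-2-(3-methylbut-2-en-1-yl)-3-[(triisopropylsilyl)oxy]cyclobut-2-en-1-one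
Product: 13 3-hydroxy-2-(3-methylbut-2-en-1-yl)cyclobut-2-en-1-one, via siloxycyclobutenone 12 (not isolated)
Conditions: Zn dust, AcOH, TMEDA, EtOH, 0 °C to rt; then 1 M HCl, THF, 0 °C
Reagents that add atoms: none
Why: Zinc reduction of an α,α-dichloro ketone (reductive dehalogenation through the zinc enolate) followed by acid hydrolysis of the vinylogous silyl ester should deliver the symmetrical 1,3-dione, which rests as its strongly acidic enol.

Step 8
Reactants: 13 3-hydroxy-2-(3-methylbut-2-en-1-yl)cyclobut-2-en-1-one; 5 allyl (3R)-3-(4-acetoxyphenyl)-3-hydroxypropanoate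
Product: 14 allyl (3S)-3-(4-acetoxyphenyl)-3-{[2-(3-methylbut-2-en-1-yl)-3-oxocyclobut-1-en-1-yl]oxy}propanoate
Conditions: PPh3, DIAD, THF, 0 °C to rt
Reagents that add atoms: none
Why: Mitsunobu etherification in which the vinylogous acid 13 should be O-alkylated by the activated benzylic alcohol with SN2 inversion, (R) to (S), C-alkylation being blocked by the prenyl group on the central carbon and benzylic ionisation being held back by the only weakly donating 4-acetoxy substituent.

Step 9
Reactants: 14 allyl (3S)-3-(4-acetoxyphenyl)-3-{[2-(3-methylbut-2-en-1-yl)-3-oxocyclobut-1-en-1-yl]oxy}propanoate; 10 triisopropyl[(5-methylhex-4-en-1-yn-1-yl)oxy]silane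
Product: 19 allyl (3S)-3-(4-acetoxyphenyl)-3-{5-hydroxy-2,4-bis(3-methylbut-2-en-1-yl)-3-[(triisopropylsilyl)oxy]phenoxy}propanoate, via alkoxy vinylketene 15 (not isolated), via vinylcyclobutenone 16 (not isolated), via dienylketene 17 (not isolated), via cyclohexadienone 18 (not isolated)
Conditions: 10 (1.8 equiv), toluene, 80 then 110 °C, sealed tube, argon
Reagents that add atoms: none
Why: Heating should open cyclobutenone 14 by four-electron electrocyclic cleavage of its C(=O)–CH2 bond to alkoxy vinylketene 15, whose ketene carbon (future C5) and prenyl-bearing carbon (future C8) add across siloxyalkyne 10 in a [2+2] cycloaddition that forms C5–C6 and C7–C8 and gives vinylcyclobutenone 16. A second four-electron opening of 16 gives dienylketene 17, and ring A closes by a thermally allowed disrotatory six-electron electrocyclisation that joins the ketene carbon C5 to the methylene terminus C4a, after which dienone 18 tautomerises to phenol 19. The closest known reaction type is the Danheiser benzannulation of cyclobutenones with siloxyalkynes to resorcinol monosilyl ethers, and 3-alkoxycyclobutenones are known to open thermally to alkoxy vinylketenes. No stereocentre is formed, and the (S)-carbinol is a spectator because no bond to it takes part and the medium contains neither acid nor base. The selectivity required is the orientation of the ketene–alkyne cycloaddition, which the polarised ynol ether secures: its nucleophilic prenyl-bearing carbon bonds to the electrophilic ketene carbon, so the siloxy group ends at C7 between the two prenyl groups, the new hydroxyl at C5 and the chiral ether at C8a, with C4a left as the only ring C–H. An excess of 10 is used so that the vinylketene is consumed by the alkyne before it can acylate the phenol that accumulates.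

Step 10
Reactants: 19 allyl (3S)-3-(4-acetoxyphenyl)-3-{5-hydroxy-2,4-bis(3-methylbut-2-en-1-yl)-3-[(triisopropylsilyl)oxy]phenoxy}propanoate
Product: 20 (3S)-3-(4-acetoxyphenyl)-3-{5-hydroxy-2,4-bis(3-methylbut-2-en-1-yl)-3-[(triisopropylsilyl)oxy]phenoxy}propanoic acid
Conditions: Pd(PPh3)4 (5 mol %), N-methylaniline (3 equiv), THF, rt
Reagents that add atoms: none
Why: Tsuji–Trost deallylation, in which zerovalent palladium ionises the allyl ester to a π-allyl complex that the amine captures, should release the acid under neutral conditions that spare the aryl acetate, the silyl ether, the prenyl groups and the elimination-prone β-aryloxy acid motif.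

Step 11
Reactants: 20 (3S)-3-(4-acetoxyphenyl)-3-{5-hydroxy-2,4-bis(3-methylbut-2-en-1-yl)-3-[(triisopropylsilyl)oxy]phenoxy}propanoic acid
Product: 22 4-[(2S)-5-hydroxy-6,8-bis(3-methylbut-2-en-1-yl)-4-oxo-7-[(triisopropylsilyl)oxy]-3,4-dihydro-2H-chromen-2-yl]phenyl acetate, via mixed anhydride 21 (not isolated)
Conditions: (CF3CO)2O (1.5 equiv), CH2Cl2, 0 °C; then sat. aq. NaHCO3
Reagents that add atoms: none
Why: Intramolecular Friedel–Crafts acylation through the mixed trifluoroacetic anhydride should close six-membered ring C at 0 °C, because C4a is the only unsubstituted ring carbon and is activated by O1 and O5 (ortho) and O7 (para), before the prenyl groups or the benzylic ether (deactivated towards ionisation by the 4-acetoxy group) respond to the trifluoroacetic acid present.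

Step 12
Reactants: 22 4-[(2S)-5-hydroxy-6,8-bis(3-methylbut-2-en-1-yl)-4-oxo-7-[(triisopropylsilyl)oxy]-3,4-dihydro-2H-chromen-2-yl]phenyl acetate
Product: 23 4-[(2S)-5,7-dihydroxy-6,8-bis(3-methylbut-2-en-1-yl)-4-oxo-3,4-dihydro-2H-chromen-2-yl]phenyl acetate
Conditions: Bu4NF, AcOH (1:1), THF, 0 °C
Reagents that add atoms: none
Why: Fluoride-induced cleavage of the aryl silyl ether, buffered with acetic acid so that the phenoxide is protonated at once, should avoid base-induced opening of the flavanone to the chalcone, which would racemise C2.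

Step 13
Reactants: 23 4-[(2S)-5,7-dihydroxy-6,8-bis(3-methylbut-2-en-1-yl)-4-oxo-3,4-dihydro-2H-chromen-2-yl]phenyl acetate
Product: 24 (2S)-5,7-dihydroxy-2-(4-hydroxyphenyl)-6,8-bis(3-methylbut-2-en-1-yl)-2,3-dihydro-4H-chromen-4-one (6,8-diprenylnaringenin)
Conditions: NH4OAc, MeOH/H2O (4:1), rt
Reagents that add atoms: none
Why: Ammonium acetate-mediated methanolysis of a phenolic acetate runs at neutral pH, so the only ester left should be removed without enolisation or retro-oxa-Michael opening at C2.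

**Compound list**

1 | 4-acetoxybenzoic acid | CC(=O)Oc1ccc(cc1)C(=O)O | starting material
2 | 2,2-dimethyl-1,3-dioxane-4,6-dione (Meldrum's acid) | CC1(C)OC(=O)CC(=O)O1 | starting material
3 | 4-[(2,2-dimethyl-4,6-dioxo-1,3-dioxan-5-ylidene)(hydroxy)methyl]phenyl acetate | CC(=O)Oc1ccc(cc1)C(O)=C1C(=O)OC(C)(C)OC1=O | intermediate
4 | allyl 3-(4-acetoxyphenyl)-3-oxopropanoate | C=CCOC(=O)CC(=O)c1ccc(OC(C)=O)cc1 | intermediate
5 | allyl (3R)-3-(4-acetoxyphenyl)-3-hydroxypropanoate | O[C@H](CC(=O)OCC=C)c1ccc(OC(C)=O)cc1 | intermediate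
6 | 1-bromo-3-methylbut-2-ene (prenyl bromide) | CC(C)=CCBr | starting material
7 | 5-methylhex-4-en-1-yne | CC(C)=CCC#C | intermediate
8 | lithium 5-methylhex-4-en-1-yn-1-ide | CC(C)=CCC#C[Li] | intermediate
9 | lithium 5-methylhex-4-en-1-yn-1-olate | CC(C)=CCC#CO[Li] | intermediate
10 | triisopropyl[(5-methylhex-4-en-1-yn-1-yl)oxy]silane | CC(C)=CCC#CO[Si](C(C)C)(C(C)C)C(C)C | intermediate
11 | 4,4-dichloro-2-(3-methylbut-2-en-1-yl)-3-[(triisopropylsilyl)oxy]cyclobut-2-en-1-one | O=C1C(CC=C(C)C)=C(O[Si](C(C)C)(C(C)C)C(C)C)C1(Cl)Cl | intermediate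
12 | 2-(3-methylbut-2-en-1-yl)-3-[(triisopropylsilyl)oxy]cyclobut-2-en-1-one | O=C1CC(O[Si](C(C)C)(C(C)C)C(C)C)=C1CC=C(C)C | intermediate
13 | 3-hydroxy-2-(3-methylbut-2-en-1-yl)cyclobut-2-en-1-one (enol of 2-prenylcyclobutane-1,3-dione) | O=C1CC(O)=C1CC=C(C)C | intermediate
14 | allyl (3S)-3-(4-acetoxyphenyl)-3-{[2-(3-methylbut-2-en-1-yl)-3-oxocyclobut-1-en-1-yl]oxy}propanoate | O=C1CC(O[C@@H](CC(=O)OCC=C)c2ccc(OC(C)=O)cc2)=C1CC=C(C)C | intermediate
15 | allyl (3S)-3-(4-acetoxyphenyl)-3-{[3-(3-methylbut-2-en-1-yl)-4-oxobuta-1,3-dien-2-yl]oxy}propanoate (alkoxy vinylketene) | O=C=C(CC=C(C)C)C(=C)O[C@@H](CC(=O)OCC=C)c1ccc(OC(C)=O)cc1 | intermediate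
16 | allyl (3S)-3-(4-acetoxyphenyl)-3-({1-[1,3-bis(3-methylbut-2-en-1-yl)-4-oxo-2-[(triisopropylsilyl)oxy]cyclobut-2-en-1-yl]ethenyl}oxy)propanoate (vinylcyclobutenone, mixture at the ring quaternary carbon) | O=C1C(CC=C(C)C)=C(O[Si](C(C)C)(C(C)C)C(C)C)C1(CC=C(C)C)C(=C)O[C@@H](CC(=O)OCC=C)c2ccc(OC(C)=O)cc2 | intermediate
17 | allyl (3S)-3-(4-acetoxyphenyl)-3-{[3,5-bis(3-methylbut-2-en-1-yl)-6-oxo-4-[(triisopropylsilyl)oxy]hexa-1,3,5-trien-2-yl]oxy}propanoate (dienylketene, ketene carbon and alkoxyvinyl group cis on the central double bond) | O=C=C(CC=C(C)C)/C(O[Si](C(C)C)(C(C)C)C(C)C)=C(CC=C(C)C)\C(=C)O[C@@H](CC(=O)OCC=C)c1ccc(OC(C)=O)cc1 | intermediate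
18 | allyl (3S)-3-(4-acetoxyphenyl)-3-{[2,4-bis(3-methylbut-2-en-1-yl)-5-oxo-3-[(triisopropylsilyl)oxy]cyclohexa-1,3-dien-1-yl]oxy}propanoate | O=C1CC(O[C@@H](CC(=O)OCC=C)c2ccc(OC(C)=O)cc2)=C(CC=C(C)C)C(O[Si](C(C)C)(C(C)C)C(C)C)=C1CC=C(C)C | intermediate
19 | allyl (3S)-3-(4-acetoxyphenyl)-3-{5-hydroxy-2,4-bis(3-methylbut-2-en-1-yl)-3-[(triisopropylsilyl)oxy]phenoxy}propanoate | C=CCOC(=O)C[C@@H](c1ccc(OC(C)=O)cc1)Oc1cc(O)c(CC=C(C)C)c(O[Si](C(C)C)(C(C)C)C(C)C)c1CC=C(C)C | intermediate
20 | (3S)-3-(4-acetoxyphenyl)-3-{5-hydroxy-2,4-bis(3-methylbut-2-en-1-yl)-3-[(triisopropylsilyl)oxy]phenoxy}propanoic acid | OC(=O)C[C@@H](c1ccc(OC(C)=O)cc1)Oc1cc(O)c(CC=C(C)C)c(O[Si](C(C)C)(C(C)C)C(C)C)c1CC=C(C)C | intermediate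
21 | (3S)-3-(4-acetoxyphenyl)-3-{5-hydroxy-2,4-bis(3-methylbut-2-en-1-yl)-3-[(triisopropylsilyl)oxy]phenoxy}propanoic trifluoroacetic anhydride | O=C(OC(=O)C(F)(F)F)C[C@@H](c1ccc(OC(C)=O)cc1)Oc1cc(O)c(CC=C(C)C)c(O[Si](C(C)C)(C(C)C)C(C)C)c1CC=C(C)C | intermediate
22 | 4-[(2S)-5-hydroxy-6,8-bis(3-methylbut-2-en-1-yl)-4-oxo-7-[(triisopropylsilyl)oxy]-3,4-dihydro-2H-chromen-2-yl]phenyl acetate | CC(C)=CCc1c(O[Si](C(C)C)(C(C)C)C(C)C)c(CC=C(C)C)c2c(c1O)C(=O)C[C@@H](c1ccc(OC(C)=O)cc1)O2 | intermediate
23 | 4-[(2S)-5,7-dihydroxy-6,8-bis(3-methylbut-2-en-1-yl)-4-oxo-3,4-dihydro-2H-chromen-2-yl]phenyl acetate | CC(C)=CCc1c(O)c(CC=C(C)C)c2c(c1O)C(=O)C[C@@H](c1ccc(OC(C)=O)cc1)O2 | intermediate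
24 | (2S)-5,7-dihydroxy-2-(4-hydroxyphenyl)-6,8-bis(3-methylbut-2-en-1-yl)-2,3-dihydro-4H-chromen-4-one (6,8-diprenylnaringenin) | CC(C)=CCc1c(O)c(CC=C(C)C)c2c(c1O)C(=O)C[C@@H](c1ccc(O)cc1)O2 | target

**Step count and risks**

Total steps: 13. Longest linear sequence: 10 steps (6 → 7 → 10 → 11 → 13 → 14 → 19 → 20 → 22 → 23 → 24, steps 4 to 13).

Steps most likely to fail:

1. Step 9 (benzannulation). The vinylogous ester 14 is stabilised by its 3-alkoxy group, so ring opening may become slower than three competing processes: thermal β-elimination of the benzylic enol ether towards the cinnamate, 1,3-silyl migration of the siloxyalkyne to a silylketene, and acylation of the accumulating phenol by the vinylketene. The fallback takes the stereocentre out of the thermal step. It sets out from 12 (isolated from step 7 by leaving out the acid treatment) and 10, which are heated together in toluene. The same cascade should then give the achiral 2,4-bis(3-methylbut-2-en-1-yl)-3,5-bis[(triisopropylsilyl)oxy]phenol F1, a robust substrate that tolerates forcing conditions. Because the two oxygens flanking the ring C–H are equivalent in the diprenylphloroglucinol core, the single free hydroxyl of F1 can serve as O1. Mitsunobu etherification of F1 with 5 (PPh3, DIAD, toluene) gives allyl (3S)-3-(4-acetoxyphenyl)-3-{2,4-bis(3-methylbut-2-en-1-yl)-3,5-bis[(triisopropylsilyl)oxy]phenoxy}propanoate F2. Deallylation as in step 10 gives (3S)-3-(4-acetoxyphenyl)-3-{2,4-bis(3-methylbut-2-en-1-yl)-3,5-bis[(triisopropylsilyl)oxy]phenoxy}propanoic acid F3. Treatment with (CF3CO)2O as in step 11 passes through the mixed trifluoroacetic anhydride of that acid F4 and closes ring C to 4-[(2S)-6,8-bis(3-methylbut-2-en-1-yl)-4-oxo-5,7-bis[(triisopropylsilyl)oxy]-3,4-dihydro-2H-chromen-2-yl]phenyl acetate F5. Bu4NF/AcOH then removes both silyl groups, and the route is rejoined at 23.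

2. Step 8 (Mitsunobu etherification). The activated β-hydroxy ester may undergo E2 elimination to the cinnamate, and partial ionisation of the benzylic oxyphosphonium ion would erode the enantiomeric purity. The fallback forms the enol ether bond at the vinylic carbon instead of at the stereocentre, so the carbinol configuration is retained. It sets out from 13 and 4. Compound 13 is converted with (COCl)2 and catalytic DMF in CH2Cl2 at 0 °C into the vinylogous acid chloride 3-chloro-2-(3-methylbut-2-en-1-yl)cyclobut-2-en-1-one F6. Compound 4 is reduced as in step 3 but with RuCl[(S,S)-TsDPEN](p-cymene) to allyl (3S)-3-(4-acetoxyphenyl)-3-hydroxypropanoate F7. Addition–elimination of F7 onto F6 (2,6-lutidine, catalytic DMAP, CH2Cl2, 0 °C) should give 14 with retention, where the route is rejoined.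

3. Step 11 (Friedel–Crafts closure of ring C). Three acid-driven processes could compete: attack of the free 5-hydroxyl on the protonated C6 prenyl alkene (chroman formation), O-trifluoroacetylation of that phenol diverting the anhydride, and heterolysis of the benzylic C–O bond with loss of configuration. The fallback removes the free phenol and replaces the Brønsted-acidic anhydride medium by a discrete acyl chloride and a Lewis acid at low temperature. It sets out from 19, which is silylated (TBSCl, imidazole, DMF) to allyl (3S)-3-(4-acetoxyphenyl)-3-{5-[(tert-butyldimethylsilyl)oxy]-2,4-bis(3-methylbut-2-en-1-yl)-3-[(triisopropylsilyl)oxy]phenoxy}propanoate F8. Deallylation as in step 10 gives (3S)-3-(4-acetoxyphenyl)-3-{5-[(tert-butyldimethylsilyl)oxy]-2,4-bis(3-methylbut-2-en-1-yl)-3-[(triisopropylsilyl)oxy]phenoxy}propanoic acid F9. 1-Chloro-N,N,2-trimethylprop-1-en-1-amine in CH2Cl2 at 0 °C converts it without free HCl into (3S)-3-(4-acetoxyphenyl)-3-{5-[(tert-butyldimethylsilyl)oxy]-2,4-bis(3-methylbut-2-en-1-yl)-3-[(triisopropylsilyl)oxy]phenoxy}propanoyl chloride F10. SnCl4 in CH2Cl2 at −78 °C then closes ring C to 4-[(2S)-5-[(tert-butyldimethylsilyl)oxy]-6,8-bis(3-methylbut-2-en-1-yl)-4-oxo-7-[(triisopropylsilyl)oxy]-3,4-dihydro-2H-chromen-2-yl]phenyl acetate F11. Bu4NF/AcOH removes both silyl groups, and the route is rejoined at 23.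

**Further compounds**

F1 | step 9 | 2,4-bis(3-methylbut-2-en-1-yl)-3,5-bis[(triisopropylsilyl)oxy]phenol | Oc1cc(O[Si](C(C)C)(C(C)C)C(C)C)c(CC=C(C)C)c(O[Si](C(C)C)(C(C)C)C(C)C)c1CC=C(C)C
F2 | step 9 | allyl (3S)-3-(4-acetoxyphenyl)-3-{2,4-bis(3-methylbut-2-en-1-yl)-3,5-bis[(triisopropylsilyl)oxy]phenoxy}propanoate | C=CCOC(=O)C[C@@H](c1ccc(OC(C)=O)cc1)Oc1cc(O[Si](C(C)C)(C(C)C)C(C)C)c(CC=C(C)C)c(O[Si](C(C)C)(C(C)C)C(C)C)c1CC=C(C)C
F3 | step 9 | (3S)-3-(4-acetoxyphenyl)-3-{2,4-bis(3-methylbut-2-en-1-yl)-3,5-bis[(triisopropylsilyl)oxy]phenoxy}propanoic acid | OC(=O)C[C@@H](c1ccc(OC(C)=O)cc1)Oc1cc(O[Si](C(C)C)(C(C)C)C(C)C)c(CC=C(C)C)c(O[Si](C(C)C)(C(C)C)C(C)C)c1CC=C(C)C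
F4 | step 9 | (3S)-3-(4-acetoxyphenyl)-3-{2,4-bis(3-methylbut-2-en-1-yl)-3,5-bis[(triisopropylsilyl)oxy]phenoxy}propanoic trifluoroacetic anhydride | O=C(OC(=O)C(F)(F)F)C[C@@H](c1ccc(OC(C)=O)cc1)Oc1cc(O[Si](C(C)C)(C(C)C)C(C)C)c(CC=C(C)C)c(O[Si](C(C)C)(C(C)C)C(C)C)c1CC=C(C)C
F5 | step 9 | 4-[(2S)-6,8-bis(3-methylbut-2-en-1-yl)-4-oxo-5,7-bis[(triisopropylsilyl)oxy]-3,4-dihydro-2H-chromen-2-yl]phenyl acetate | CC(C)=CCc1c(O[Si](C(C)C)(C(C)C)C(C)C)c(CC=C(C)C)c2c(c1O[Si](C(C)C)(C(C)C)C(C)C)C(=O)C[C@@H](c1ccc(OC(C)=O)cc1)O2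
F6 | step 8 | 3-chloro-2-(3-methylbut-2-en-1-yl)cyclobut-2-en-1-one | O=C1CC(Cl)=C1CC=C(C)C
F7 | step 8 | allyl (3S)-3-(4-acetoxyphenyl)-3-hydroxypropanoate | O[C@@H](CC(=O)OCC=C)c1ccc(OC(C)=O)cc1
F8 | step 11 | allyl (3S)-3-(4-acetoxyphenyl)-3-{5-[(tert-butyldimethylsilyl)oxy]-2,4-bis(3-methylbut-2-en-1-yl)-3-[(triisopropylsilyl)oxy]phenoxy}propanoate | C=CCOC(=O)C[C@@H](c1ccc(OC(C)=O)cc1)Oc1cc(O[Si](C)(C)C(C)(C)C)c(CC=C(C)C)c(O[Si](C(C)C)(C(C)C)C(C)C)c1CC=C(C)C
F9 | step 11 | (3S)-3-(4-acetoxyphenyl)-3-{5-[(tert-butyldimethylsilyl)oxy]-2,4-bis(3-methylbut-2-en-1-yl)-3-[(triisopropylsilyl)oxy]phenoxy}propanoic acid | OC(=O)C[C@@H](c1ccc(OC(C)=O)cc1)Oc1cc(O[Si](C)(C)C(C)(C)C)c(CC=C(C)C)c(O[Si](C(C)C)(C(C)C)C(C)C)c1CC=C(C)C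
F10 | step 11 | (3S)-3-(4-acetoxyphenyl)-3-{5-[(tert-butyldimethylsilyl)oxy]-2,4-bis(3-methylbut-2-en-1-yl)-3-[(triisopropylsilyl)oxy]phenoxy}propanoyl chloride | ClC(=O)C[C@@H](c1ccc(OC(C)=O)cc1)Oc1cc(O[Si](C)(C)C(C)(C)C)c(CC=C(C)C)c(O[Si](C(C)C)(C(C)C)C(C)C)c1CC=C(C)C
F11 | step 11 | 4-[(2S)-5-[(tert-butyldimethylsilyl)oxy]-6,8-bis(3-methylbut-2-en-1-yl)-4-oxo-7-[(triisopropylsilyl)oxy]-3,4-dihydro-2H-chromen-2-yl]phenyl acetate | CC(C)=CCc1c(O[Si](C(C)C)(C(C)C)C(C)C)c(CC=C(C)C)c2c(c1O[Si](C)(C)C(C)(C)C)C(=O)C[C@@H](c1ccc(OC(C)=O)cc1)O2
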